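**Retrosynthetic overview**

- Numbering used here: eight-membered ring C1 (carries the side chain), C2=C3 (butenolide alkene; C2 bears the CH2O, C3 the C=O), C4/C5 (cyclopropane), C6 (CHMe), C7 (CH2), C8 (CHOH); C9 is the side-chain stereocentre.
- Late stage: the isopropylidene terminus comes from cross-metathesis of a terminal alkene, the cyclopropane from hydroxyl-directed Simmons–Smith reaction of a Z C4=C5 alkene, and the C8 hydroxyl from reduction of a C8 ketone.
- Key disconnection: the eight-membered ring is closed at C6–C7 by a Claisen shift of a 2-methylene-dihydropyran (oxygen bridging C4 and C8), itself made in the same flask by gold-catalysed 6-exo-dig cyclisation of an acyclic alkynyl carbinol. The enabling feature is that C8 (carbinol carbon), C7, C6 and the cyclopropane bond C4–C5 of the eight-membered ring map onto a gamma,delta-unsaturated ketone (C8=O, C4=C5), while the butenolide C2=C3 bond holds C1 and C4 cis.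
- The alkynyl carbinol comes from a butenyl butyrolactone (C9 by Evans alkylation), furan-2(5H)-one and crotonaldehyde: Michael–aldol union (C1 set trans to C9 on the lactone ring), lactone-to-alkyne homologation, dehydrogenation to the butenolide, CBS reduction (C4).
- Ring order: auxiliary gamma-lactone (opened again later) → butenolide → transient dihydropyran → eight-membered ring → cyclopropane.

Key step: step 11

Remark: the two sp3 carbons of the second lactone ring, the transient carbinol carbon and the lactol carbon are formed as epimer mixtures. They are absent from the target and are removed in steps 5, 7 and 9, so they are left open in names and SMILES.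

**Step 1**
Reactants: 1 (R)-4-benzyloxazolidin-2-one; 2 hex-5-enoyl chloride
Product: 3 (R)-4-benzyl-3-(hex-5-enoyl)oxazolidin-2-one
Conditions: n-BuLi, THF, −78 °C; then 2, −78 to 0 °C
Reagents that add atoms: none
Why: N-acylation of the lithiated Evans auxiliary by an acid chloride is a standard imide formation and creates no stereocentre.

**Step 2**
Reactants: 3 (R)-4-benzyl-3-(hex-5-enoyl)oxazolidin-2-one; 4 tert-butyl bromoacetate
Product: 5 tert-butyl (S)-3-[(R)-4-benzyl-2-oxooxazolidine-3-carbonyl]hept-6-enoate
Conditions: NaN(SiMe3)2, THF, −78 °C; then 4, −78 to −40 °C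
Reagents that add atoms: none
Why: In this Evans asymmetric alkylation the chelated Z-sodium enolate is attacked on the face opposite the benzyl group of the (R)-auxiliary, which should set the side-chain stereocentre C9 as S.

**Step 3**
Reactants: 5 tert-butyl (S)-3-[(R)-4-benzyl-2-oxooxazolidine-3-carbonyl]hept-6-enoate
Product: 7 (S)-4-(but-3-en-1-yl)dihydrofuran-2(3H)-one, via tert-butyl (S)-3-(hydroxymethyl)hept-6-enoate 6 (not isolated)
Conditions: LiBH4, MeOH (1.5 equiv), THF, 0 °C; then TsOH·H2O (10 mol %), toluene, 60 °C
Reagents that add atoms: none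
Why: Reductive removal of the auxiliary with borohydride (the tert-butyl ester is spared) followed by acid-catalysed lactonisation should give the beta-substituted gamma-butyrolactone without touching C9.

**Step 4**
Reactants: 7 (S)-4-(but-3-en-1-yl)dihydrofuran-2(3H)-one; 8 furan-2(5H)-one; 9 (E)-but-2-enal
Product: 11 (3R,4S)-4-(but-3-en-1-yl)-3-{4-[(E)-1-hydroxybut-2-en-1-yl]-5-oxotetrahydrofuran-3-yl}dihydrofuran-2(3H)-one, via lithium enolate of the Michael adduct 10 (not isolated)
Conditions: LiN(i-Pr)2, THF, −78 °C; then 8, −78 °C; then 9, −78 °C; AcOH quench at −78 °C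
Reagents that add atoms: none
Why: In this tandem Michael addition–aldol reaction the lactone enolate should add to the butenolide anti to the butenyl group at C9, which fixes C1 trans to C9 (R), and the new enolate is trapped 1,2 by the enal, the other new centres being left uncontrolled because they are erased in steps 5 and 9.

**Step 5**
Reactants: 11 the Michael–aldol adduct
Product: 12 (3R,4S)-3-{4-[(E)-but-2-enoyl]-5-oxotetrahydrofuran-3-yl}-4-(but-3-en-1-yl)dihydrofuran-2(3H)-one
Conditions: Dess–Martin periodinane, CH2Cl2, 0 to 23 °C
Reagents that add atoms: none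
Why: Dess–Martin oxidation of the allylic beta-hydroxy lactone should give the 2-acyl lactone under neutral conditions, removing the uncontrolled carbinol centre and making the neighbouring centre epimerisable.

**Step 6**
Reactants: 12 the acyl bis-lactone
Product: 14 3-[(E)-but-2-enoyl]-4-[(3R,4S)-4-(but-3-en-1-yl)-2-hydroxytetrahydrofuran-3-yl]dihydrofuran-2(3H)-one, via sodium enolate of the acyl lactone 13 (not isolated)
Conditions: NaH (1.05 equiv), THF, 0 °C; then i-Bu2AlH (1.2 equiv), −78 °C; aqueous potassium sodium tartrate
Reagents that add atoms: none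
Why: Partial reduction of a gamma-lactone to its lactol with i-Bu2AlH should be chemoselective because the acidic 2-acyl lactone is first converted into its delocalised enolate, which is inert to hydride (in situ protection of a 1,3-dicarbonyl).

**Step 7**
Reactants: 14 the lactol
Product: 15 (2S,3R)-2-(but-3-en-1-yl)-3-{4-[(E)-but-2-enoyl]-5-oxotetrahydrofuran-3-yl}pent-4-yn-1-ol
Conditions: dimethyl (1-diazo-2-oxopropyl)phosphonate, K2CO3, MeOH, 0 to 23 °C
Reagents that add atoms: dimethyl (1-diazo-2-oxopropyl)phosphonate CC(=O)C(=[N+]=[N-])P(=O)(OC)OC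
Why: Ohira–Bestmann (Seyferth–Gilbert) homologation of the lactol through its open hydroxy aldehyde should give the terminal alkyne and free the primary alcohol, while the acyl lactone is again masked as its enolate and C1 is held trans to C9 by the lactol ring until it opens.

**Step 8**
Reactants: 15 the alkynol
Product: 16 (2S,3R)-2-(but-3-en-1-yl)-3-{4-[(E)-but-2-enoyl]-5-oxotetrahydrofuran-3-yl}pent-4-yn-1-yl acetate
Conditions: Ac2O, pyridine, CH2Cl2, 0 °C
Reagents that add atoms: acetic anhydride CC(=O)OC(C)=O
Why: Standard acetylation of the primary alcohol installs the acetate of the target early and at the same time blocks the competing 5-exo cyclisation of this oxygen in step 11.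

**Step 9**
Reactants: 16 the acetate
Product: 19 (2S,3S)-2-(but-3-en-1-yl)-3-{4-[(E)-but-2-enoyl]-5-oxo-2,5-dihydrofuran-3-yl}pent-4-yn-1-yl acetate, via alpha-phenylselanyl acyl lactone 17 (not isolated), via selenoxide 18 (not isolated)
Conditions: PhSeCl, pyridine, CH2Cl2, 0 °C; then 30% H2O2, 0 to 23 °C (no amine base in the oxidation or work-up)
Reagents that add atoms: none
Why: Selenenylation of the 1,3-dicarbonyl followed by selenoxide syn-elimination (the only beta-hydrogen is on C2) should introduce the C2=C3 butenolide double bond and thereby erase both uncontrolled lactone stereocentres.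

**Step 10**
Reactants: 19 the acyl butenolide
Product: 20 (2S,3S)-2-(but-3-en-1-yl)-3-{4-[(S,E)-1-hydroxybut-2-en-1-yl]-5-oxo-2,5-dihydrofuran-3-yl}pent-4-yn-1-yl acetate
Conditions: (R)-2-methyl-CBS-oxazaborolidine (20 mol %), catecholborane, toluene, −78 °C
Reagents that add atoms: none
Why: In this Corey–Bakshi–Shibata 1,2-reduction the fully substituted butenolide flank should act as the large group and the (E)-propenyl as the small one, so that the (R)-catalyst delivers hydride to give the (S)-carbinol at C4 under reagent control.

**Step 11**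
Reactants: 20 the alkynyl carbinol
Product: 22 butenolide-fused (1R,6S,Z)-cycloocta-2,4-dienone (C8 ketone), via exocyclic enol ether 21 (not isolated)
Conditions: Ph3PAuNTf2 (5 mol %), 2,6-di-tert-butyl-4-methylpyridine (10 mol %), 4 Å molecular sieves, toluene, 23 °C; then 110 °C, sealed tube
Reagents that add atoms: none
Why: The gold catalyst activates the terminal alkyne for anti-addition of the C4 hydroxyl to the internal carbon C8, and protodeauration gives the 2-methylene-3,6-dihydro-2H-pyran 21, an allyl vinyl ether that on heating should undergo a concerted [3,3] sigmatropic (Claisen) shift in which the O–C4 bond breaks and the C6–C7 bond forms. The closest known reactions are the tandem alkynol cycloisomerisation–Claisen rearrangement used for cycloheptenones and the Claisen ring expansion of 2-methylene-6-vinyltetrahydropyrans to cyclooct-4-enones. The oxacycle closes in the 6-exo-dig mode, and the eight-membered carbocycle closes by ring expansion of that oxacycle through a chair-like six-atom array bridged by the C1–C2=C3 tether (a bicyclo[3.3.1]-type transition state), which forces the new C4=C5 bond to be Z. The C6 stereocentre is set by 1,3-chirality transfer from C4: with the (S)-carbinol and the (E)-propenyl group the methyl points outward (pseudo-equatorial) and C7 bonds to the face from which oxygen departs, giving 6S, while the C1 side chain sits pseudo-equatorially. The step needs attack by the secondary and not the primary oxygen (secured by the acetate), an exocyclic and not an endocyclic enol ether and a [3,3] shift and not ionisation of the doubly allylic C–O bond (secured by the acid-free gold triflimide, the hindered pyridine buffer and neutral thermolysis), and a chair and not a boat array (secured by the sp2 carbons C2 and C3 of the tether, which remove the transannular contact with C6).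

**Step 12**
Reactants: 22 the cyclooctadienone
Product: 23 butenolide-fused (1R,6S,8S,Z)-cycloocta-2,4-dienol
Conditions: (R)-2-methyl-CBS-oxazaborolidine (20 mol %), catecholborane, toluene, −78 °C
Reagents that add atoms: none
Why: CBS reduction of the ring ketone with the branched C1 flank as the large group should give the 8S alcohol, the catalyst bias being reinforced by hydride approach anti to the C1 side chain, and the non-basic conditions avoid epimerisation of the acidic C1–H.

**Step 13**
Reactants: 23 the dienol
Product: 24 the target skeleton with a but-3-enyl group in place of the 4-methylpent-3-enyl group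
Conditions: Et2Zn, CH2I2, CH2Cl2, −10 to 0 °C
Reagents that add atoms: diiodomethane ICI
Why: In this hydroxyl-directed Simmons–Smith (Furukawa) cyclopropanation the zinc alkoxide at C8 should deliver the carbenoid to the Z C4=C5 bond on its own face, which is also anti to the C6 methyl, setting C4 and C5 (both R), while the tetrasubstituted butenolide alkene and the remote monosubstituted alkene react more slowly.

**Step 14**
Reactants: 24 the cyclopropane
Product: 25 target, CNP0267808.2
Conditions: 2-methylbut-2-ene (excess), second-generation Grubbs catalyst (5 mol %), CH2Cl2, 40 °C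
Reagents that add atoms: 2-methylbut-2-ene CC=C(C)C
Why: Olefin cross-metathesis of the terminal alkene with 2-methylbut-2-ene should convert it into the isopropylidene terminus, the tetrasubstituted butenolide alkene, cyclopropane, free alcohol and acetate being inert to the ruthenium carbene.

**Compound list**

1 | (R)-4-benzyloxazolidin-2-one | O=C1N[C@H](Cc2ccccc2)CO1 | starting material
2 | hex-5-enoyl chloride | C=CCCCC(Cl)=O | starting material
3 | (R)-4-benzyl-3-(hex-5-enoyl)oxazolidin-2-one | C=CCCCC(=O)N1[C@H](Cc2ccccc2)COC1=O | intermediate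
4 | tert-butyl bromoacetate | CC(C)(C)OC(=O)CBr | starting material
5 | tert-butyl (S)-3-[(R)-4-benzyl-2-oxooxazolidine-3-carbonyl]hept-6-enoate | C=CCC[C@@H](CC(=O)OC(C)(C)C)C(=O)N1[C@H](Cc2ccccc2)COC1=O | intermediate
6 | tert-butyl (S)-3-(hydroxymethyl)hept-6-enoate | C=CCC[C@@H](CC(=O)OC(C)(C)C)CO | intermediate
7 | (S)-4-(but-3-en-1-yl)dihydrofuran-2(3H)-one | C=CCC[C@H]1CC(=O)OC1 | intermediate
8 | furan-2(5H)-one | O=C1C=CCO1 | starting material
9 | (E)-but-2-enal | C/C=C/C=O | starting material
10 | lithium 4-[(3R,4S)-4-(but-3-en-1-yl)-2-oxotetrahydrofuran-3-yl]-4,5-dihydrofuran-2-olate (enolate of the Michael adduct) | [Li+].C=CCC[C@@H]1COC(=O)[C@H]1C2COC([O-])=C2 | intermediate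
11 | (3R,4S)-4-(but-3-en-1-yl)-3-{4-[(E)-1-hydroxybut-2-en-1-yl]-5-oxotetrahydrofuran-3-yl}dihydrofuran-2(3H)-one | C=CCC[C@@H]1COC(=O)[C@H]1C2COC(=O)C2C(O)/C=C/C | intermediate
12 | (3R,4S)-3-{4-[(E)-but-2-enoyl]-5-oxotetrahydrofuran-3-yl}-4-(but-3-en-1-yl)dihydrofuran-2(3H)-one | C=CCC[C@@H]1COC(=O)[C@H]1C2COC(=O)C2C(=O)/C=C/C | intermediate
13 | sodium enolate of 12 (deprotonated between the ketone and the lactone carbonyl) | [Na+].C=CCC[C@@H]1COC(=O)[C@H]1C2COC(=O)C2=C([O-])/C=C/C | intermediate
14 | 3-[(E)-but-2-enoyl]-4-[(3R,4S)-4-(but-3-en-1-yl)-2-hydroxytetrahydrofuran-3-yl]dihydrofuran-2(3H)-one (lactol) | C=CCC[C@@H]1COC(O)[C@H]1C2COC(=O)C2C(=O)/C=C/C | intermediate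
15 | (2S,3R)-2-(but-3-en-1-yl)-3-{4-[(E)-but-2-enoyl]-5-oxotetrahydrofuran-3-yl}pent-4-yn-1-ol | C=CCC[C@H](CO)[C@@H](C#C)C1COC(=O)C1C(=O)/C=C/C | intermediate
16 | (2S,3R)-2-(but-3-en-1-yl)-3-{4-[(E)-but-2-enoyl]-5-oxotetrahydrofuran-3-yl}pent-4-yn-1-yl acetate | C=CCC[C@H](COC(C)=O)[C@@H](C#C)C1COC(=O)C1C(=O)/C=C/C | intermediate
17 | 16 carrying a phenylselanyl group on the carbon between the ketone and the lactone carbonyl | C=CCC[C@H](COC(C)=O)[C@@H](C#C)C1COC(=O)C1([Se]c1ccccc1)C(=O)/C=C/C | intermediate
18 | selenoxide of 17 | C=CCC[C@H](COC(C)=O)[C@@H](C#C)C1COC(=O)C1([Se](=O)c1ccccc1)C(=O)/C=C/C | intermediate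
19 | (2S,3S)-2-(but-3-en-1-yl)-3-{4-[(E)-but-2-enoyl]-5-oxo-2,5-dihydrofuran-3-yl}pent-4-yn-1-yl acetate | C=CCC[C@H](COC(C)=O)[C@@H](C#C)C1=C(C(=O)/C=C/C)C(=O)OC1 | intermediate
20 | (2S,3S)-2-(but-3-en-1-yl)-3-{4-[(S,E)-1-hydroxybut-2-en-1-yl]-5-oxo-2,5-dihydrofuran-3-yl}pent-4-yn-1-yl acetate | C=CCC[C@H](COC(C)=O)[C@@H](C#C)C1=C([C@@H](O)/C=C/C)C(=O)OC1 | intermediate
21 | butenolide-fused 2-methylene-3,6-dihydro-2H-pyran (ring oxygen joins C4 and C8; C8=CH2; C4 S with (E)-prop-1-enyl; C1 R with the (S)-1-acetoxyhex-5-en-2-yl chain) | C=CCC[C@H](COC(C)=O)[C@H]1C(=C)O[C@@H](/C=C/C)C2=C1COC2=O | intermediate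
22 | butenolide-fused cycloocta-2,4-dienone (C8 ketone; C4=C5 Z; 6S methyl; 1R (S)-1-acetoxyhex-5-en-2-yl chain) | C=CCC[C@H](COC(C)=O)[C@H]1C(=O)C[C@H](C)/C=C\C2=C1COC2=O | intermediate
23 | 8S alcohol of 22 | C=CCC[C@H](COC(C)=O)[C@H]1[C@@H](O)C[C@H](C)/C=C\C2=C1COC2=O | intermediate
24 | target skeleton with a but-3-enyl in place of the 4-methylpent-3-enyl group (cyclopropane 4R,5R) | C=CCC[C@H](COC(C)=O)[C@H]1[C@@H](O)C[C@H](C)[C@H]3C[C@H]3C2=C1COC2=O | intermediate
25 | CNP0267808.2 | CC(C)=CCC[C@H](COC(C)=O)[C@H]1[C@@H](O)C[C@H](C)[C@H]3C[C@H]3C2=C1COC2=O | target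

**Step count and risks**

Total steps: 14. Longest linear sequence: 14 (from 1 and 2; 4, 8 and 9 enter as commercial inputs).

Steps most likely to fail:

Step 11. What may go wrong: acid-promoted migration of the exocyclic enol ether double bond into the ring, or ionisation of the doubly allylic C–O bond (1,3-shift, loss of the carbinol configuration), may outrun the [3,3] shift. The fallback sets out from 20 and returns at 22, generating the enol ether by the neutral selenide route. Semihydrogenation of the terminal alkyne (H2, Pd/CaCO3 poisoned with Pb(OAc)2, quinoline) should give the vinyl carbinol F1. N-(Phenylseleno)phthalimide with catalytic camphorsulfonic acid should then close the pyran by 6-exo selenoetherification to the phenylselanylmethyl dihydropyran F2. Oxidation with NaIO4 gives the selenoxide F3, which on heating in toluene with 2,6-di-tert-butyl-4-methylpyridine should eliminate to 21 and rearrange in the same flask to 22.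

Step 10. What may go wrong: poor facial discrimination, because both flanks of the ketone are alkenyl, or uncatalysed background reduction of the activated ketone, would give both C4 epimers. The fallback sets out from 19 and returns at 20, replacing asymmetric reduction by resolution. Luche reduction (NaBH4, CeCl3, MeOH, −78 °C) should give 20 together with its C4 epimer F4. The two are diastereomers and can be separated by lipase-catalysed acetylation (Burkholderia cepacia lipase, vinyl acetate), which by Kazlauskas' rule should acylate the (R)-carbinol to the acetate F5 and leave 20.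

Step 13. What may go wrong: slow carbenoid delivery to the conjugated, electron-poorer C4=C5 bond would let cyclopropanation of the terminal alkene compete (loss of chemoselectivity). The fallback sets out from 23 and returns at 25, reversing the last two operations and changing the carbene source. Cross-metathesis of 23 with 2-methylbut-2-ene (second-generation Grubbs catalyst) should first give the isopropylidene-terminated dienol F6; the ring alkene, flanked by a fully substituted and a branched carbon, is expected to stay out of metathesis. Pd(OAc)2-catalysed decomposition of diazomethane (Et2O, 0 °C) should then cyclopropanate only the cis-disubstituted C4=C5 bond, since trisubstituted and tetrasubstituted alkenes are inert to this reagent, from the face anti to the C6 methyl, giving 25.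

**Further compounds**

F1 | step 11 | (2S,3R)-2-(but-3-en-1-yl)-3-{4-[(S,E)-1-hydroxybut-2-en-1-yl]-5-oxo-2,5-dihydrofuran-3-yl}pent-4-en-1-yl acetate | C=CCC[C@H](COC(C)=O)[C@@H](C=C)C1=C([C@@H](O)/C=C/C)C(=O)OC1
F2 | step 11 | butenolide-fused 2-(phenylselanylmethyl)-3,6-dihydro-2H-pyran (saturated analogue of 21 at C8) | C=CCC[C@H](COC(C)=O)[C@H]1C(C[Se]c2ccccc2)O[C@@H](/C=C/C)C3=C1COC3=O
F3 | step 11 | selenoxide of F2 | C=CCC[C@H](COC(C)=O)[C@H]1C(C[Se](=O)c2ccccc2)O[C@@H](/C=C/C)C3=C1COC3=O
F4 | step 10 | C4 epimer of 20 ((R)-carbinol) | C=CCC[C@H](COC(C)=O)[C@@H](C#C)C1=C([C@H](O)/C=C/C)C(=O)OC1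
F5 | step 10 | acetate of F4 | C=CCC[C@H](COC(C)=O)[C@@H](C#C)C1=C([C@H](OC(C)=O)/C=C/C)C(=O)OC1
F6 | step 13 | 23 with the 4-methylpent-3-enyl terminus | CC(C)=CCC[C@H](COC(C)=O)[C@H]1[C@@H](O)C[C@H](C)/C=C\C2=C1COC2=O
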